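**Plan**

- Retrosynthetic cuts: first the three ester C–O bonds (one acetate, two isobutyrates), then the oxirane bonds C2–C3 and C3–O1 (one CH2 removed), then the aryl–C(=O) bond, and last the ether C–O bond of the glycolic arm.
- Enabling feature: the three-membered ring O1–C2–C3 has an unsubstituted methylene C3 and a fully substituted C2 (aryl ring and CH2OAc arm), so it is a ketone carbonyl C2=O1 to which one CH2 has been added.
- Forward order: 4-bromo-3-hydroxybenzoic acid is reduced and bis-silylated, the arylmagnesium reagent is acylated with a PMB-glycolic N-methoxy-N-methylamide to complete the chain, and the oxirane, the only ring formed, closes in step 6.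
- Stereochemistry: the single stereocentre C2 is set in step 6 by catalyst control (LaLi3[(S)-binaphthoxide]3, methylide to the Si face of the ketone). PMB removal, acetylation and silyl-to-isobutyryl exchange never break a bond at C2.

Key step: step 6

Abbreviations: TBS = tert-butyldimethylsilyl, PMB = 4-methoxybenzyl.

Assumption: the (S)-binaphthoxide complex is taken as the antipode that sends the methylide to the Si face of ketone 10 (CH2OPMB in the place methyl takes in aryl methyl ketones); should the sense prove opposite, the (R)-binaphthoxide complex is used and nothing else changes.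

**Route**

Step 1
Reactants: 1 4-bromo-3-hydroxybenzoic acid
Product: 2 2-bromo-5-(hydroxymethyl)phenol
Conditions: BH3·THF (3 equiv), THF, 0 °C to rt; H2O quench
Reagents that add atoms: none
Why: Borane reduction of a carboxylic acid proceeds through acyloxyboranes and is chemoselective, leaving the aryl bromide untouched and the phenol as a borate that hydrolyses on work-up.

Step 2
Reactants: 2 2-bromo-5-(hydroxymethyl)phenol
Product: 3 1-bromo-2-(TBS-oxy)-4-(TBS-oxymethyl)benzene
Conditions: TBSCl (2.4 equiv), imidazole, DMF, rt
Reagents that add atoms: tert-butyldimethylsilyl chloride, CC(C)(C)[Si](C)(C)Cl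
Why: Imidazole-promoted silyl ether formation caps the phenol and the primary alcohol with groups that survive organomagnesium and ylide chemistry and can leave together under fluoride at the end.

Step 3
Reactants: 4 2-chloro-N-methoxy-N-methylacetamide; 5 4-methoxybenzyl alcohol
Product: 7 2-(4-methoxybenzyloxy)-N-methoxy-N-methylacetamide, via sodium 4-methoxybenzyl oxide 6 (not isolated)
Conditions: NaH, THF, 0 °C; then 4, Bu4NI (cat.), 0 °C to rt
Reagents that add atoms: none
Why: Williamson ether synthesis, in which the alkoxide displaces the activated α-chloride much faster than it attacks the poorly electrophilic amide carbonyl.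

Step 4
Reactants: 3 1-bromo-2-(TBS-oxy)-4-(TBS-oxymethyl)benzene; 7 2-(4-methoxybenzyloxy)-N-methoxy-N-methylacetamide
Product: 10 2-(4-methoxybenzyloxy)-1-[2-(TBS-oxy)-4-(TBS-oxymethyl)phenyl]ethanone, via arylmagnesium bromide 8 (not isolated), via magnesium hemiaminal chelate 9 (not isolated)
Conditions: Mg turnings (iBu2AlH-activated), LiCl, THF, 25 °C; then 7, 0 °C; sat. aq. NH4Cl
Reagents that add atoms: none
Why: LiCl-assisted magnesium insertion into the aryl C–Br bond gives a Grignard reagent whose covalent C–Mg bond should not trigger the O-to-C silyl shift known for the aryllithium, and its addition to the amide stops at chelate 9 (Weinreb ketone synthesis), which releases the ketone only on quench.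

Step 5
Reactants: 11 trimethylsulfoxonium iodide
Product: 12 dimethyloxosulfonium methylide
Conditions: NaH, THF, reflux; filtered under argon, titrated, used as THF solution
Reagents that add atoms: none
Why: Deprotonation of the sulfoxonium salt (Corey–Chaykovsky ylide formation) gives the stabilised methylide, and filtration keeps hydride and sodium salts away from the chiral catalyst of the next step.

Step 6
Reactants: 10 2-(4-methoxybenzyloxy)-1-[2-(TBS-oxy)-4-(TBS-oxymethyl)phenyl]ethanone; 12 dimethyloxosulfonium methylide
Product: 14 (2S)-2-[2-(TBS-oxy)-4-(TBS-oxymethyl)phenyl]-2-[(4-methoxybenzyloxy)methyl]oxirane, via sulfoxonium betaine 13 (not isolated)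
Conditions: LaLi3[(S)-binaphthoxide]3 (5 mol %), [2,4,6-(MeO)3C6H2]3P=O (5 mol %), 5 Å molecular sieves, THF, rt; 12 (1.2 equiv) added slowly
Reagents that add atoms: none
Why: Proposed new method: the closest known reaction is the LaLi3(binaphthoxide)3/triarylphosphine oxide-catalysed Corey–Chaykovsky epoxidation of aryl methyl ketones, which is asked here to accept an aryl alkoxymethyl ketone, a substrate class on which it has not been shown. Lewis-acidic lanthanum binds the carbonyl oxygen of 10 and a lithium aryloxide arm of the same complex carries the methylide, so that C2–C3 should form inside the chiral pocket on the Si face and give betaine 13. Intramolecular SN2 attack of the betaine oxygen on C3 then expels dimethyl sulfoxide, a 3-exo-tet closure that makes C3–O1 and the only ring of the molecule. The C2 stereocentre is fixed in the addition step by the binaphthoxide ligand (catalyst control), because ring closure takes place at C3 and does not touch C2. The step needs enantioface selectivity at the carbonyl and addition in preference to enolisation or acyl transfer. The substrate provides the first through the size gap between the ortho-silyloxyaryl flank and the slim CH2OPMB arm, and the second through an α-oxygen that raises carbonyl electrophilicity, an aryl side without enolisable hydrogen, and an ether arm that has no acyl group to pass to the betaine alkoxide.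

Step 7
Reactants: 14 (2S)-2-[2-(TBS-oxy)-4-(TBS-oxymethyl)phenyl]-2-[(4-methoxybenzyloxy)methyl]oxirane
Product: 15 {(2R)-2-[2-(TBS-oxy)-4-(TBS-oxymethyl)phenyl]oxiran-2-yl}methanol
Conditions: DDQ (1.3 equiv), CH2Cl2/pH 7 phosphate buffer, 0 °C
Reagents that add atoms: none
Why: Oxidative PMB ether cleavage, in which DDQ takes hydride only from the electron-rich 4-methoxybenzyl position and the buffered two-phase medium hydrolyses the oxocarbenium ion without acid reaching the oxirane or the silyl ethers; C2 is untouched and its descriptor changes from S to R only because the CIP ranking of the two CH2 groups is reversed.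

Step 8
Reactants: 15 {(2R)-2-[2-(TBS-oxy)-4-(TBS-oxymethyl)phenyl]oxiran-2-yl}methanol
Product: 16 {(2S)-2-[2-(TBS-oxy)-4-(TBS-oxymethyl)phenyl]oxiran-2-yl}methyl acetate
Conditions: Ac2O, pyridine, DMAP (cat.), CH2Cl2, 0 °C
Reagents that add atoms: acetic anhydride, CC(=O)OC(C)=O
Why: DMAP-catalysed acylation of an unhindered primary alcohol under mild basic conditions, under which the only Payne rearrangement open to 15 is degenerate and returns the same enantiomer, so C2 is not at risk.

Step 9
Reactants: 16 {(2S)-2-[2-(TBS-oxy)-4-(TBS-oxymethyl)phenyl]oxiran-2-yl}methyl acetate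
Product: 17 {(2S)-2-[2-(2-methylpropanoyloxy)-4-(2-methylpropanoyloxymethyl)phenyl]oxiran-2-yl}methyl acetate (CNP0151517.1)
Conditions: (iPrCO)2O (5 equiv), DMAP (cat.), THF, 0 °C; Bu4NF (THF solution, 2.5 equiv) added slowly
Reagents that add atoms: isobutyric anhydride, CC(C)C(=O)OC(=O)C(C)C
Why: One-pot fluoride desilylation–acylation, in which Si–F bond formation frees the aryloxide and the benzylic alkoxide and the anhydride already present acylates them at once, so that no phenoxide lingers next to the oxirane and the primary acetate meets no free hydroxyl to migrate to.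

**Compound list**

1 | 4-bromo-3-hydroxybenzoic acid | OC(=O)c1ccc(Br)c(O)c1 | starting material
2 | 2-bromo-5-(hydroxymethyl)phenol | OCc1ccc(Br)c(O)c1 | intermediate
3 | 1-bromo-2-(tert-butyldimethylsilyloxy)-4-(tert-butyldimethylsilyloxymethyl)benzene | CC(C)(C)[Si](C)(C)OCc1ccc(Br)c(O[Si](C)(C)C(C)(C)C)c1 | intermediate
4 | 2-chloro-N-methoxy-N-methylacetamide | CON(C)C(=O)CCl | starting material
5 | 4-methoxybenzyl alcohol | COc1ccc(CO)cc1 | starting material
6 | sodium 4-methoxybenzyl oxide | [Na+].[O-]Cc1ccc(OC)cc1 | intermediate
7 | 2-(4-methoxybenzyloxy)-N-methoxy-N-methylacetamide | COc1ccc(COCC(=O)N(C)OC)cc1 | intermediate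
8 | [2-(tert-butyldimethylsilyloxy)-4-(tert-butyldimethylsilyloxymethyl)phenyl]magnesium bromide (LiCl complex in THF) | CC(C)(C)[Si](C)(C)OCc1ccc([Mg]Br)c(O[Si](C)(C)C(C)(C)C)c1 | intermediate
9 | bromomagnesium alkoxide of the N-methoxy-N-methyl hemiaminal formed from 8 and 7 (tetrahedral chelate) | COc1ccc(COCC(O[Mg]Br)(N(C)OC)c2ccc(CO[Si](C)(C)C(C)(C)C)cc2O[Si](C)(C)C(C)(C)C)cc1 | intermediate
10 | 2-(4-methoxybenzyloxy)-1-[2-(tert-butyldimethylsilyloxy)-4-(tert-butyldimethylsilyloxymethyl)phenyl]ethanone | COc1ccc(COCC(=O)c2ccc(CO[Si](C)(C)C(C)(C)C)cc2O[Si](C)(C)C(C)(C)C)cc1 | intermediate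
11 | trimethylsulfoxonium iodide | C[S+](C)(C)=O.[I-] | starting material
12 | dimethyloxosulfonium methylide | C[S+](C)(=O)[CH2-] | intermediate
13 | (2R)-2-aryl-1-(dimethyloxosulfonio)-3-(4-methoxybenzyloxy)propan-2-olate (catalyst-bound betaine, same spatial arrangement at C2 as 14) | COc1ccc(COC[C@]([O-])(c2ccc(CO[Si](C)(C)C(C)(C)C)cc2O[Si](C)(C)C(C)(C)C)C[S+](C)(C)=O)cc1 | intermediate
14 | (2S)-2-[2-(tert-butyldimethylsilyloxy)-4-(tert-butyldimethylsilyloxymethyl)phenyl]-2-[(4-methoxybenzyloxy)methyl]oxirane | COc1ccc(COC[C@]2(c3ccc(CO[Si](C)(C)C(C)(C)C)cc3O[Si](C)(C)C(C)(C)C)CO2)cc1 | intermediate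
15 | {(2R)-2-[2-(tert-butyldimethylsilyloxy)-4-(tert-butyldimethylsilyloxymethyl)phenyl]oxiran-2-yl}methanol | OC[C@]1(c2ccc(CO[Si](C)(C)C(C)(C)C)cc2O[Si](C)(C)C(C)(C)C)CO1 | intermediate
16 | {(2S)-2-[2-(tert-butyldimethylsilyloxy)-4-(tert-butyldimethylsilyloxymethyl)phenyl]oxiran-2-yl}methyl acetate | CC(=O)OC[C@]1(c2ccc(CO[Si](C)(C)C(C)(C)C)cc2O[Si](C)(C)C(C)(C)C)CO1 | intermediate
17 | {(2S)-2-[2-(2-methylpropanoyloxy)-4-(2-methylpropanoyloxymethyl)phenyl]oxiran-2-yl}methyl acetate (CNP0151517.1) | CC(=O)OC[C@]1(c2ccc(COC(=O)C(C)C)cc2OC(=O)C(C)C)CO1 | target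

**Step count and risks**

Total step count: 9 (steps 3 and 5 prepare the two side components).
Longest linear sequence: 7 steps (1, 2, 4, 6, 7, 8, 9) from 4-bromo-3-hydroxybenzoic acid.

Steps most likely to fail:

1. Step 6 (proposed new method). The risks are poor enantioface selection with an arm larger than methyl, slow addition at the ortho-substituted carbonyl, and silyl transfer from the aryl ether to binaphthoxide. The fallback uses known chemistry, sets out from ketone 10 and comes back at epoxy alcohol 15. Wittig methylenation (Ph3P=CH2 from Ph3PCH3Br and KOtBu, THF) should give 2-[2-(TBS-oxy)-4-(TBS-oxymethyl)phenyl]allyl 4-methoxybenzyl ether F1. DDQ in buffered CH2Cl2 should then free 2-[2-(TBS-oxy)-4-(TBS-oxymethyl)phenyl]prop-2-en-1-ol F2. Sharpless asymmetric epoxidation of this 2-substituted allylic alcohol (Ti(OiPr)4, D-(−)-diethyl tartrate, tBuOOH, 4 Å molecular sieves, CH2Cl2, −20 °C) should deliver 15 directly; the D-tartrate is the antipode expected to give (R)-configured 2-substituted glycidols. The route continues with step 8.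

2. Step 9. The risks are opening of the oxirane by the neighbouring aryloxide (ortho-quinone methide pathway) and scrambling of the acetate by fluoride or alkoxide before acylation is complete. The fallback sets out from 16 and comes back at 17. Desilylation is run under buffered, non-basic conditions (Bu4NF/AcOH 1:1, THF, 0 °C), so that the phenol is never present as its anion, and {(2S)-2-[2-hydroxy-4-(hydroxymethyl)phenyl]oxiran-2-yl}methyl acetate F3 is isolated. Both hydroxyls are then acylated in a separate operation with isobutyric anhydride, pyridine and catalytic DMAP in CH2Cl2 at 0 °C.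

3. Step 7. The risk is acid-promoted ionisation of the benzylic C2–O bond (oxirane opening or Meinwald-type rearrangement) by the acidic hydroquinone formed from DDQ while the ring still carries the electron-releasing silyloxy group. The fallback inverts the end game, setting out from 14 and coming back at 17. The fluoride/isobutyric anhydride exchange of step 9 is applied first to 14 and should give 4-{(2S)-2-[(4-methoxybenzyloxy)methyl]oxiran-2-yl}-3-(2-methylpropanoyloxy)benzyl 2-methylpropanoate F4, whose ester-bearing ring supports a benzylic cation far less. Buffered DDQ should then free 4-[(2R)-2-(hydroxymethyl)oxiran-2-yl]-3-(2-methylpropanoyloxy)benzyl 2-methylpropanoate F5. F5 is acetylated at once (Ac2O, pyridine, 0 °C) to outrun aryl-to-alkyl isobutyryl migration, giving 17.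

Further compounds
F1 | step 6 | 2-[2-(tert-butyldimethylsilyloxy)-4-(tert-butyldimethylsilyloxymethyl)phenyl]allyl 4-methoxybenzyl ether | COc1ccc(COCC(=C)c2ccc(CO[Si](C)(C)C(C)(C)C)cc2O[Si](C)(C)C(C)(C)C)cc1
F2 | step 6 | 2-[2-(tert-butyldimethylsilyloxy)-4-(tert-butyldimethylsilyloxymethyl)phenyl]prop-2-en-1-ol | OCC(=C)c1ccc(CO[Si](C)(C)C(C)(C)C)cc1O[Si](C)(C)C(C)(C)C
F3 | step 9 | {(2S)-2-[2-hydroxy-4-(hydroxymethyl)phenyl]oxiran-2-yl}methyl acetate | CC(=O)OC[C@]1(c2ccc(CO)cc2O)CO1
F4 | step 7 | 4-{(2S)-2-[(4-methoxybenzyloxy)methyl]oxiran-2-yl}-3-(2-methylpropanoyloxy)benzyl 2-methylpropanoate | COc1ccc(COC[C@]2(c3ccc(COC(=O)C(C)C)cc3OC(=O)C(C)C)CO2)cc1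
F5 | step 7 | 4-[(2R)-2-(hydroxymethyl)oxiran-2-yl]-3-(2-methylpropanoyloxy)benzyl 2-methylpropanoate | OC[C@]1(c2ccc(COC(=O)C(C)C)cc2OC(=O)C(C)C)CO1
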